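## Structural features

The target is a flavone: benzene ring A is fused to the 4-pyranone ring C, and C2 of ring C is joined by one sp2–sp2 bond to C1' of a separate benzene ring B. Ring A carries a hydroxyl at C5, hydrogen-bonded to the C4 carbonyl, and a methoxyl at C7. Ring B is oxygenated on four adjacent carbons: hydroxyls at C2' and C5' (a para-hydroquinone) enclose methoxyls at C3' and C4', and only C6' carries hydrogen. The target has no stereocentre and no stereogenic double bond; the only stereo-elements on the route are an E alkene and a racemic carbinol carbon, both consumed when ring B forms. The fragile parts are the electron-rich hydroquinone, which air oxidises to the quinone (fastest in base), and the pyranone, which hard nucleophiles open at C2. The real difficulty is the oxygen pattern, not the carbon skeleton: ring B needs two free and two methylated oxygens in fixed order and ring A one of each, so a route from a polymethoxyarene must tell apart ethers of nearly equal reactivity. The key step uses the fact that C2'(OH)–C3'(OMe)–C4'(OMe)–C5'(OH) is the four-carbon core of a squaric diester and C6'–C1' is a two-carbon alkene already attached to C2 of ring C, so ring B closes by forming only C1'–C2', with both hydroxyls free and both methoxyls in place.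

## Logic of the disconnections

16 to 15. The benzyl–oxygen bond on the C5 oxygen is cut last. The C5 hydroxyl has to be masked earlier, because a metal phenoxide chelated to the C4 carbonyl would act like a Lewis acid there and could steer metalation from C2 to C3. A benzyl ether is chosen because it leaves under reducing, neutral conditions that also protect the hydroquinone. Nothing is gained in skeleton. The forward step must leave the C2–C3 double bond alone and be run without air.

15 to 12 (through 14 and 13). The C1'–C2' bond of ring B is cut, the phenol is taken back to its keto form, and the C2'–C5' bond of a four-membered ring is restored. This replaces a tetra-oxygenated arene with a squarate adduct in which all four oxygens are already correct, so no ring B oxygen is ever differentiated. The forward step needs the alkenyl group, not the hydroxyl, to turn toward the ketene. Because 12 ring-opens on warming, every operation before it must run at or below room temperature.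

12 to 7 and 11. The sp2–sp2 bond between C2 of ring C and the vinyl carbon is cut, which makes the route convergent. A vinyl–lithium or vinyl–magnesium species cannot coexist with the pyranone, so the metal (tin) is placed on the squarate half and the halide on the chromone half. The forward coupling must work at room temperature under neutral conditions, tolerate the free tertiary alcohol and keep the E geometry.

11 to 9 and 10, and 10 to 8. The bond between the carbinol carbon and the vinyl carbon is cut, which is the 1,2-addition of a vinyl anion to one of the two equivalent carbonyls of 9. The anion 10 is traced to 8 by tin–lithium exchange, which keeps the E geometry and leaves the second tin as the coupling handle. The forward step must stop at mono-addition and must add to the carbonyl rather than in conjugate fashion, hence low temperature and inverse addition.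

7 to 5 (through 6). The C2–I bond is cut back to a C2–H bond. This is the shortest access to a 2-halochromone. The forward step needs metalation at C2 rather than C3 and a carbon–metal bond mild enough not to open the pyranone, which points to a zinc amide base used without added Lewis acid.

5 to 3 (through 4). The O1–C2 and C2–C3 bonds are cut, so C2 comes from a one-carbon formamide acetal and ring C closes by the free phenol adding to an enaminone. The forward step needs the phenol ortho to the acetyl group free and the benzyl ether stable to brief acid.

3 to 1 and 2. The benzyl–oxygen bond is cut. Since 1 is symmetric, either hydroxyl may be alkylated, and the one left over becomes O1. The forward step must stop at mono-alkylation, which is helped by the hydrogen bond between the remaining phenol and the ketone.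

## Other disconnections considered

Alternative 1: The cut is C4–C4a of ring C. In the forward direction (Z)-3-(3,5-dimethoxyphenoxy)-3-(2,3,4,5-tetramethoxyphenyl)prop-2-enoic acid A2 would be activated with P2O5 in MeSO3H, and its acyl carbon would attack the ortho carbon of the aryloxy ring to give 5,7-dimethoxy-2-(2,3,4,5-tetramethoxyphenyl)chromen-4-one A1.
- In its favour: the aryloxy ring is symmetric and doubly activated, so the site of acylation is unambiguous. The chemistry is robust acid chemistry without tin, palladium or cryogenics. The carbon skeleton should be reached in about four steps, fewer than the chosen plan; on step count to the skeleton this alternative is the better one.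
- Against it: A1 carries six methyl ethers, and three (C5, C2', C5') must be cleaved while three (C7, C3', C4') stay. The C5 ether can be removed by chelation to the carbonyl. The ring B pair would need an oxidative demethylation across the para positions and a re-reduction, in the presence of an electron-rich ring A. That is at least three more steps, each with a chemoselectivity burden.
- Mechanistically, the acylium ion can also attack the activated C6' of ring B if the acid geometry places the carboxyl next to that ring, which would give an indenone.
- Comparison: the alternative builds the skeleton faster, but the chosen plan supplies the ring B oxygens already differentiated and closes ring B by a unimolecular pericyclic step with no competing site. Overall the chosen plan should be shorter to the target and more selective.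

Alternative 2: The cuts are O1–C8a, C4–C4a and O1–C2, so all of ring C is made in one operation. In the forward direction CsF would release the aryne from 3,5-dimethoxy-2-(trimethylsilyl)phenyl trifluoromethanesulfonate A4 in the presence of 3-[2,5-bis(benzyloxy)-3,4-dimethoxyphenyl]prop-2-ynoic acid A5. The carboxylate oxygen would add to the aryne, the aryl anion would take the acyl carbon, and the phenoxide would close onto the ynone to give 2-[2,5-bis(benzyloxy)-3,4-dimethoxyphenyl]-5,7-dimethoxychromen-4-one A3.
- In its favour: three bonds form in one flask, which is better than the chosen key step in bond count and convergence. Both methoxyls of the aryne direct the oxygen nucleophile to the carbon that becomes C8a, so the regiochemistry is reinforced. The ring B hydroxyls are masked as benzyl ethers, which would come off by hydrogenolysis, equal to the chosen plan on that point.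
- Against it: neither A4 nor A5 is a catalogue compound, and each needs several steps. Ring A arrives with both oxygens methylated, so a selective C5 demethylation remains.
- Mechanistically, the ortho-hydroxyaryl ynone can also close in the five-membered (aurone) sense, and an electron-rich aryl group on the alkyne makes the ynone a weaker acceptor. Decarboxylation of the propiolic acid competes with capture of the aryne.
- Comparison: the key step of this alternative is the more powerful one, but the whole route should be several steps longer and keeps one ether differentiation. The chosen plan has none and uses two commercial building blocks for ring B.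

Alternative 3: The cuts are C1'–C2' and C5'–C6' of ring B. In the forward direction tert-butyl[(3,4-dimethoxyfuran-2-yl)oxy]dimethylsilane A7 would add across the alkyne of 5-(benzyloxy)-2-ethynyl-7-methoxy-4H-chromen-4-one A8, and the oxygen bridge would open to give 5-(benzyloxy)-2-{2-[(tert-butyldimethylsilyl)oxy]-5-hydroxy-3,4-dimethoxyphenyl}-7-methoxychromen-4-one A6.
- In its favour: it shares the idea of building ring B from a four-carbon unit that already carries the four oxygens, so it is equal to the chosen plan on oxygen differentiation. The regiochemistry is polarity-matched, since the nucleophilic C5 of the furan meets the electrophilic alkyne terminus. A6 is a mono-silylated hydroquinone and would be less air-sensitive than 15; on product handling this alternative is the better one.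
- Against it: A8 would need two further steps from 7 (alkynylation and desilylation), and A7 is a moisture-sensitive silyl ketene acetal that has to be made. A desilylation is also added at the end.
- Mechanistically, the cycloaddition is bimolecular onto a moderately activated alkyne. It can stop at a vinylogous Michael adduct, and the C2–C3 double bond of the pyranone is a second dienophile.
- Comparison: structurally the two plans are close. The chosen plan forms one bond, not two, but does so in a unimolecular, reagent-free step from a precursor that is two to three steps shorter.

Key step: step 6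

Remark on the chemistry: the carbinol carbon of 11 and 12 is the only stereocentre on the route; it is assumed to form racemic, which is harmless because step 6 destroys it. Compounds 12 and 15 were checked atom by atom and are constitutional isomers (C25H22O8).

## Route

Step 1
Reactants: 1 2',6'-dihydroxy-4'-methoxyacetophenone; 2 benzyl bromide
Product: 3 2'-(benzyloxy)-6'-hydroxy-4'-methoxyacetophenone
Conditions: 2 (1.05 equiv), K2CO3, acetone, reflux
Reagents that add atoms: none
Why: Williamson ether synthesis; 1 is symmetric, and after the first alkylation the remaining phenol is held in a strong hydrogen bond to the ketone and is much less nucleophilic, so near-stoichiometric bromide should stop at the monoether.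

Step 2
Reactants: 3 2'-(benzyloxy)-6'-hydroxy-4'-methoxyacetophenone
Product: 5 5-(benzyloxy)-7-methoxy-4H-chromen-4-one, via enaminone 4 (not isolated)
Conditions: DMF-DMA, toluene, 100 °C; concentrate; then conc. HCl, CH2Cl2, 20 °C
Reagents that add atoms: N,N-dimethylformamide dimethyl acetal, COC(OC)N(C)C
Why: Condensation of the methyl ketone with the amide acetal gives the E enaminone, and acid then promotes intramolecular oxa-Michael addition of the free phenol and loss of dimethylamine (enaminone-to-chromone cyclisation); the benzyl ether should survive brief acid at room temperature.

Step 3
Reactants: 5 5-(benzyloxy)-7-methoxy-4H-chromen-4-one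
Product: 7 5-(benzyloxy)-2-iodo-7-methoxy-4H-chromen-4-one, via chromon-2-ylzinc chloride 6 (not isolated)
Conditions: TMPZnCl·LiCl (1.2 equiv), THF, −30 → 0 °C; then I2, THF, 0 → 20 °C
Reagents that add atoms: iodine, [I][I]
Why: Directed C–H zincation with a hindered zinc amide, a reaction type known for chromones: without added Lewis acid the most acidic hydrogen, at C2 next to the ring oxygen, is removed, the covalent carbon–zinc bond does not open the pyranone, and iodolysis gives the 2-iodide.

Step 4
Reactants: 8 (E)-1,2-bis(tributylstannyl)ethene; 9 dimethyl squarate
Product: 11 rac-4-hydroxy-2,3-dimethoxy-4-[(E)-2-(tributylstannyl)ethenyl]cyclobut-2-en-1-one, via stannylvinyllithium 10 (not isolated)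
Conditions: n-BuLi (1.0 equiv), THF, −78 °C; cannulate into 9, THF, −78 °C; NH4Cl aq., −78 °C
Reagents that add atoms: none
Why: Tin–lithium exchange gives the E vinyllithium with retention, and its 1,2-addition to one of the two equivalent carbonyls of the squarate ester (the usual mode for organolithiums at −78 °C) gives the tertiary carbinol as a racemate; inverse addition and a cold quench guard against double addition.

Step 5
Reactants: 7 5-(benzyloxy)-2-iodo-7-methoxy-4H-chromen-4-one; 11 rac-4-hydroxy-2,3-dimethoxy-4-[(E)-2-(tributylstannyl)ethenyl]cyclobut-2-en-1-one
Product: 12 rac-4-{(E)-2-[5-(benzyloxy)-7-methoxy-4-oxo-4H-chromen-2-yl]ethenyl}-4-hydroxy-2,3-dimethoxycyclobut-2-en-1-one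
Conditions: Pd2(dba)3 (2.5 mol %), AsPh3 (20 mol %), CuI (10 mol %), DMF, 20 °C, dark, Ar
Reagents that add atoms: none
Why: Stille cross-coupling: zerovalent palladium inserts readily into the activated C2–I bond of this vinylogous acyl iodide, AsPh3 and CuI speed tin-to-palladium transfer so no heating is needed, the E geometry is retained and the neutral medium tolerates the free tertiary alcohol; at 20 °C the cyclobutenone should not yet ring-open.

Step 6
Reactants: 12 rac-4-{(E)-2-[5-(benzyloxy)-7-methoxy-4-oxo-4H-chromen-2-yl]ethenyl}-4-hydroxy-2,3-dimethoxycyclobut-2-en-1-one
Product: 15 5-(benzyloxy)-2-(2,5-dihydroxy-3,4-dimethoxyphenyl)-7-methoxy-4H-chromen-4-one, via dienylketene 13 (not isolated), via cyclohexadienone 14 (not isolated)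
Conditions: degassed toluene (0.02 M), 110 °C, Ar; work-up under Ar with Na2S2O4 aq.
Reagents that add atoms: none
Why: Moore-type thermal ring expansion of a 4-alkenyl-4-hydroxycyclobutenone, the closest known reaction type being the rearrangement of squarate-derived alkenylcyclobutenones to hydroquinones. Heat breaks the bond between the carbonyl carbon (future C2') and the carbinol carbon (future C5') of the four-membered ring in a conrotatory four-electron opening to dienylketene 13. The selectivity the step needs is torquoselectivity: the hydroxyl on the carbinol carbon is a lone-pair donor and rotates outward, so the alkenyl arm turns inward and lies cis to the ketene across the new C4'=C5' bond (Z). A thermally allowed disrotatory six-electron electrocyclisation then joins the ketene carbon C2' to the alkene carbon C1' and closes the six-membered ring B as cyclohexadienone 14; this is a pericyclic closure of a hexatriene and not a polar ring closure. The E alkene keeps the bulky chromone on the outside of the closing terminus and its hydrogen on the inside, so the closure is not hindered. The sp3 carbon created at C1' in 14 lies alpha to the new ketone and loses its hydrogen on enolisation, which aromatises ring B to 15; no stereocentre survives, and the racemic carbinol centre of 12 disappears as well. The step is a reagent-free isomerisation at 110 °C, under which the benzyl ether, the methyl ethers and the pyranone are inert. Air is excluded and the work-up is reductive (Na2S2O4) because 15 is an electron-rich hydroquinone.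

Step 7
Reactants: 15 5-(benzyloxy)-2-(2,5-dihydroxy-3,4-dimethoxyphenyl)-7-methoxy-4H-chromen-4-one
Product: 16 2-(2,5-dihydroxy-3,4-dimethoxyphenyl)-5-hydroxy-7-methoxy-4H-chromen-4-one (CNP0170944.0)
Conditions: H2 (1 atm), 10% Pd/C, degassed EtOAc–MeOH, 20 °C; filter under Ar
Reagents that add atoms: none
Why: Catalytic hydrogenolysis of an aryl benzyl ether; the conjugated C2–C3 double bond of a flavone and the aryl methyl ethers are normally untouched at 1 atm and room temperature, and the reducing atmosphere keeps the hydroquinone from oxidising.

## Compound list

1 | 2',6'-dihydroxy-4'-methoxyacetophenone | CC(=O)c1c(O)cc(OC)cc1O | starting material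
2 | benzyl bromide | BrCc1ccccc1 | starting material
3 | 2'-(benzyloxy)-6'-hydroxy-4'-methoxyacetophenone | CC(=O)c1c(O)cc(OC)cc1OCc1ccccc1 | intermediate
4 | (E)-1-[2-(benzyloxy)-6-hydroxy-4-methoxyphenyl]-3-(dimethylamino)prop-2-en-1-one | CN(C)/C=C/C(=O)c1c(O)cc(OC)cc1OCc1ccccc1 | intermediate (not isolated)
5 | 5-(benzyloxy)-7-methoxy-4H-chromen-4-one | COc1cc(OCc2ccccc2)c2c(=O)ccoc2c1 | intermediate
6 | [5-(benzyloxy)-7-methoxy-4-oxo-4H-chromen-2-yl]zinc chloride (LiCl complex) | COc1cc(OCc2ccccc2)c2c(=O)cc([Zn]Cl)oc2c1 | intermediate (not isolated)
7 | 5-(benzyloxy)-2-iodo-7-methoxy-4H-chromen-4-one | COc1cc(OCc2ccccc2)c2c(=O)cc(I)oc2c1 | intermediate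
8 | (E)-1,2-bis(tributylstannyl)ethene | CCCC[Sn](CCCC)(CCCC)/C=C/[Sn](CCCC)(CCCC)CCCC | starting material
9 | dimethyl squarate (3,4-dimethoxycyclobut-3-ene-1,2-dione) | COC1=C(OC)C(=O)C1=O | starting material
10 | (E)-[2-(tributylstannyl)ethenyl]lithium | [Li]/C=C/[Sn](CCCC)(CCCC)CCCC | intermediate (not isolated)
11 | rac-4-hydroxy-2,3-dimethoxy-4-[(E)-2-(tributylstannyl)ethenyl]cyclobut-2-en-1-one | COC1=C(OC)C(O)(/C=C/[Sn](CCCC)(CCCC)CCCC)C1=O | intermediate
12 | rac-4-{(E)-2-[5-(benzyloxy)-7-methoxy-4-oxo-4H-chromen-2-yl]ethenyl}-4-hydroxy-2,3-dimethoxycyclobut-2-en-1-one | COC1=C(OC)C(O)(/C=C/c2cc(=O)c3c(OCc4ccccc4)cc(OC)cc3o2)C1=O | intermediate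
13 | (3Z,5E)-6-[5-(benzyloxy)-7-methoxy-4-oxo-4H-chromen-2-yl]-4-hydroxy-2,3-dimethoxyhexa-1,3,5-trien-1-one | O=C=C(OC)/C(OC)=C(/O)\C=C\c1cc(=O)c2c(OCc3ccccc3)cc(OC)cc2o1 | intermediate (not isolated)
14 | rac-6-[5-(benzyloxy)-7-methoxy-4-oxo-4H-chromen-2-yl]-4-hydroxy-2,3-dimethoxycyclohexa-2,4-dien-1-one | O=C1C(OC)=C(OC)C(O)=CC1c1cc(=O)c2c(OCc3ccccc3)cc(OC)cc2o1 | intermediate (not isolated)
15 | 5-(benzyloxy)-2-(2,5-dihydroxy-3,4-dimethoxyphenyl)-7-methoxy-4H-chromen-4-one | COc1cc(OCc2ccccc2)c2c(=O)cc(-c3cc(O)c(OC)c(OC)c3O)oc2c1 | intermediate
16 | 2-(2,5-dihydroxy-3,4-dimethoxyphenyl)-5-hydroxy-7-methoxy-4H-chromen-4-one (CNP0170944.0) | COc1cc(O)c2c(=O)cc(-c3cc(O)c(OC)c(OC)c3O)oc2c1 | target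

## Step count and risks

Total step count: 7. Longest linear sequence: 6 steps (steps 1, 2, 3, 5, 6 and 7); step 4 makes the second fragment.

Least certain steps:

Step 6 (key step). The most likely trouble is partial aerial oxidation of the electron-rich hydroquinone during work-up and chromatography, which would give redox mixtures. A smaller risk is lactonisation of the ketene by the hydroxyl if some inward rotation of the hydroxyl occurs. The fallback sets out from 12 and accepts the oxidation. After the thermolysis, the cooled solution is treated with Ag2O to give the air-stable 2-[5-(benzyloxy)-7-methoxy-4-oxo-4H-chromen-2-yl]-5,6-dimethoxycyclohexa-2,5-diene-1,4-dione F1, which can be purified without precautions. Hydrogenation of F1 over Pd/C then reduces the quinone and cleaves the benzyl ether in one operation, and the route is rejoined at 16.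

Step 5. Tin-to-palladium transfer may be slow at the low temperature that the labile cyclobutenone imposes, so loss of tin by protonation and homocoupling of the stannane could compete. Premature ring expansion in the presence of metal salts is also possible. The fallback sets out from 11 and 5. Iododestannylation of 11 (I2, CH2Cl2, 0 °C) gives rac-4-hydroxy-4-[(E)-2-iodoethenyl]-2,3-dimethoxycyclobut-2-en-1-one F2. Zinc reagent 6, made from 5 as in step 3, is coupled with F2 in a Negishi reaction (Pd(OAc)2, SPhos, THF, 20 °C), which tolerates the tertiary alcohol. The route is rejoined at 12 without isolating 7.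

Step 3. Metalation may go to C3 if the metal is held between the C4 carbonyl and the C5 ether oxygen, or the C2-metalated pyranone may ring-open. The fallback sets out from 3 and needs no metalation of the heterocycle. Condensation of 3 with CS2 and KOt-Bu in THF gives 5-(benzyloxy)-4-hydroxy-7-methoxy-2H-chromene-2-thione F3. S-Methylation (MeI, K2CO3, acetone) gives 5-(benzyloxy)-7-methoxy-2-(methylsulfanyl)-4H-chromen-4-one F4. F4 is joined to 11 by a thioether–stannane coupling of the Liebeskind–Srogl type (Pd2(dba)3, tri(2-furyl)phosphine, CuO2PPh2, THF, 20–40 °C). The route is rejoined at 12.

Step 4. Incomplete tin–lithium exchange would leave butyllithium to add to the squarate; a second addition to the product and loss of tin on silica are also possible. The fallback sets out from 9 and separates carbon–carbon bond formation from the introduction of tin. Ethynylmagnesium bromide (THF, −78 °C) gives rac-4-ethynyl-4-hydroxy-2,3-dimethoxycyclobut-2-en-1-one F5. Palladium-catalysed syn hydrostannation (Bu3SnH, PdCl2(PPh3)2, THF, 0 °C) should place tin at the unhindered terminus with E geometry. The route is rejoined at 11.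

Step 7. Traces of tin or iodide may poison the catalyst, the C2–C3 double bond may be slowly saturated on long exposure, and the product may re-oxidise during filtration in air. The fallback sets out from 15 and replaces hydrogenolysis by Lewis-acid debenzylation: BCl3 with pentamethylbenzene as cation scavenger in CH2Cl2 at −78 °C, then a methanol quench. The ether peri to the carbonyl is the most labile one, and the methyl ethers should survive at this temperature. The route is rejoined at 16 with no new intermediate.

## Further compounds

F1 | step 6 | 2-[5-(benzyloxy)-7-methoxy-4-oxo-4H-chromen-2-yl]-5,6-dimethoxycyclohexa-2,5-diene-1,4-dione | COC1=C(OC)C(=O)C(c2cc(=O)c3c(OCc4ccccc4)cc(OC)cc3o2)=CC1=O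
F2 | step 5 | rac-4-hydroxy-4-[(E)-2-iodoethenyl]-2,3-dimethoxycyclobut-2-en-1-one | COC1=C(OC)C(O)(/C=C/I)C1=O
F3 | step 3 | 5-(benzyloxy)-4-hydroxy-7-methoxy-2H-chromene-2-thione | COc1cc(OCc2ccccc2)c2c(O)cc(=S)oc2c1
F4 | step 3 | 5-(benzyloxy)-7-methoxy-2-(methylsulfanyl)-4H-chromen-4-one | COc1cc(OCc2ccccc2)c2c(=O)cc(SC)oc2c1
F5 | step 4 | rac-4-ethynyl-4-hydroxy-2,3-dimethoxycyclobut-2-en-1-one | COC1=C(OC)C(O)(C#C)C1=O
F0 | step 7 | none | none
A1 | alternative 1 | 5,7-dimethoxy-2-(2,3,4,5-tetramethoxyphenyl)chromen-4-one | COc1cc(OC)c2c(=O)cc(-c3cc(OC)c(OC)c(OC)c3OC)oc2c1
A2 | alternative 1 | (Z)-3-(3,5-dimethoxyphenoxy)-3-(2,3,4,5-tetramethoxyphenyl)prop-2-enoic acid | OC(=O)/C=C(\Oc1cc(OC)cc(OC)c1)c1cc(OC)c(OC)c(OC)c1OC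
A3 | alternative 2 | 2-[2,5-bis(benzyloxy)-3,4-dimethoxyphenyl]-5,7-dimethoxychromen-4-one | COc1cc(OC)c2c(=O)cc(-c3cc(OCc4ccccc4)c(OC)c(OC)c3OCc3ccccc3)oc2c1
A4 | alternative 2 | 3,5-dimethoxy-2-(trimethylsilyl)phenyl trifluoromethanesulfonate | COc1cc(OC)c([Si](C)(C)C)c(OS(=O)(=O)C(F)(F)F)c1
A5 | alternative 2 | 3-[2,5-bis(benzyloxy)-3,4-dimethoxyphenyl]prop-2-ynoic acid | OC(=O)C#Cc1cc(OCc2ccccc2)c(OC)c(OC)c1OCc1ccccc1
A6 | alternative 3 | 5-(benzyloxy)-2-{2-[(tert-butyldimethylsilyl)oxy]-5-hydroxy-3,4-dimethoxyphenyl}-7-methoxychromen-4-one | COc1cc(OCc2ccccc2)c2c(=O)cc(-c3cc(O)c(OC)c(OC)c3O[Si](C)(C)C(C)(C)C)oc2c1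
A7 | alternative 3 | tert-butyl[(3,4-dimethoxyfuran-2-yl)oxy]dimethylsilane | COc1coc(O[Si](C)(C)C(C)(C)C)c1OC
A8 | alternative 3 | 5-(benzyloxy)-2-ethynyl-7-methoxy-4H-chromen-4-one | COc1cc(OCc2ccccc2)c2c(=O)cc(C#C)oc2c1
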